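**Plan**

- The retrosynthesis first cuts the depside C(=O)–O bond between the ring A carbonyl and O-4 of ring B, with the ring B acid masked as a benzyl ester. This gives 2,4-dimethoxy-3,6-dimethylbenzoic acid and benzyl 2,4-dihydroxy-3,6-dimethylbenzoate; the acid is simply the O-methylated, debenzylated form of that same ester.
- The shared arene is taken back to a non-aromatic benzyl 3,6-dimethyl-2,4-dioxocyclohexane-1-carboxylate, which is cut at C1–C6 and C2–C3 into dibenzyl malonate and (E)-hex-4-en-3-one.
- Feature used: in ring A (and equally in ring B) the carboxyl carbon on C1, oxygen on C2, methyl on C3, oxygen on C4 and methyl on C6 occupy five adjacent ring carbons, and only C5 carries hydrogen. This is atom for atom the pattern of a 3,6-dimethyl-2,4-dioxocyclohexane-1-carboxylate, so ring construction sets what aromatic substitution could not.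
- Forward: a Michael–Claisen annulation closes the only new ring (step 1) and chlorination–dehydrochlorination aromatizes it (step 2). One portion is O-methylated and hydrogenolysed to the ring A acid (steps 3 and 4), which acylates O-4 of a second portion (step 5); hydrogenolysis then unmasks the ring B acid (step 6).
- Stereochemistry: the target has no stereocentre. The three sp3 centres formed in step 1 are uncontrolled and are erased in step 2.

Key step: step 1

Remark on the chemistry: the annulation product is drawn as its triketo form, although it should exist mainly as an enol and as a mixture of diastereomers. This is immaterial because the aromatization removes every sp3 centre. Benzyl esters are used throughout so that one aromatized intermediate serves both rings and no hindered ester has to be saponified.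

**Step 1**
Reactants: 1 dibenzyl malonate; 2 (E)-hex-4-en-3-one
Product: 4 benzyl 3,6-dimethyl-2,4-dioxocyclohexane-1-carboxylate, via dibenzyl 2-(4-oxohexan-2-yl)malonate 3 (not isolated)
Conditions: NaH (1.1 equiv), BnOH (1.2 equiv), THF, 0 °C (forms NaOBn); 1, then 2 added slowly, 0 °C to reflux; cold 1 M HCl work-up
Reagents that add atoms: none
Why: Sodium benzyloxide deprotonates 1, and the soft malonate anion adds 1,4 to C5 of enone 2 (Michael addition), forming the bond that becomes C1–C6 of the ring and giving 3 as its enolate. Proton exchange moves the enolate to the ethyl side of the ketone, whose methylene carbon attacks one benzyl ester carbonyl and expels benzyloxide (intramolecular Claisen condensation of the Dieckmann kind), forming the C2–C3 bond. The closest known reaction type is the Michael–Claisen annulation of malonic esters with α,β-unsaturated ketones to dihydroresorcylates; the ring closes in the 6-exo-trig mode. The three new sp3 centres (C1, C3, C6) are under no control, C1 and C3 being epimerizable through the enol, and none survives step 2. The selectivity needed is regiochemical and is fixed by connectivity, because only the ethyl methylene can reach an ester through a six-membered transition state (the other α-carbon would close a four-membered ring), while 1,4- over 1,2-addition follows from the stabilized nucleophile. Matching the alkoxide to the ester keeps any ester exchange degenerate, and deprotonation of the acidic β-diketone product pulls the equilibria forward.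

**Step 2**
Reactants: 4 benzyl 3,6-dimethyl-2,4-dioxocyclohexane-1-carboxylate
Product: 6 benzyl 2,4-dihydroxy-3,6-dimethylbenzoate, via benzyl 3-chloro-3,6-dimethyl-2,4-dioxocyclohexane-1-carboxylate 5 (not isolated)
Conditions: NCS (1.0 equiv), DMF, 0 °C to rt; then 90 °C
Reagents that add atoms: none
Why: Electrophilic chlorination of the β-diketone enol at C3 should give 5, which loses HCl by 1,4-elimination through its C1=C2 enol (hydrogen from C6, chloride from C3) and tautomerizes to the resorcinol; this is the halogenation–dehydrohalogenation aromatization of dihydroresorcylates, and a single equivalent of NCS limits chlorination of the product ring.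

**Step 3**
Reactants: 6 benzyl 2,4-dihydroxy-3,6-dimethylbenzoate (first portion)
Product: 7 benzyl 2,4-dimethoxy-3,6-dimethylbenzoate
Conditions: MeI (3 equiv), K2CO3 (3 equiv), DMF, 50 °C
Reagents that add atoms: iodomethane, CI
Why: Williamson ether synthesis, in which both phenoxides are O-methylated by SN2 attack on MeI; excess reagent and warm DMF should overcome the lower reactivity of the hydrogen-bonded 2-OH, and the benzyl ester is inert to K2CO3.

**Step 4**
Reactants: 7 benzyl 2,4-dimethoxy-3,6-dimethylbenzoate
Product: 8 2,4-dimethoxy-3,6-dimethylbenzoic acid
Conditions: H2 (1 atm), 10% Pd/C, EtOAc, rt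
Reagents that add atoms: none
Why: Catalytic hydrogenolysis of the benzylic C–O bond releases the acid under neutral conditions, which avoids saponifying a doubly ortho-substituted ester; the aryl methyl ethers and the arene are not touched.

**Step 5**
Reactants: 8 2,4-dimethoxy-3,6-dimethylbenzoic acid; 6 benzyl 2,4-dihydroxy-3,6-dimethylbenzoate (second portion)
Product: 10 benzyl 4-[(2,4-dimethoxy-3,6-dimethylbenzoyl)oxy]-2-hydroxy-3,6-dimethylbenzoate, via 2,4-dimethoxy-3,6-dimethylbenzoic trifluoroacetic anhydride 9 (not isolated)
Conditions: TFAA (4 equiv), toluene, rt
Reagents that add atoms: none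
Why: Depside-forming esterification through the mixed anhydride 9 (TFAA activation), from which a doubly ortho-substituted, electron-rich acid readily transfers its acyl group; the 4-OH of 6 should react in preference to the 2-OH, which is hydrogen-bonded to the ester carbonyl and flanked on both sides.

**Step 6**
Reactants: 10 benzyl 4-[(2,4-dimethoxy-3,6-dimethylbenzoyl)oxy]-2-hydroxy-3,6-dimethylbenzoate
Product: 11 diffractaic acid (4-[(2,4-dimethoxy-3,6-dimethylbenzoyl)oxy]-2-hydroxy-3,6-dimethylbenzoic acid)
Conditions: H2 (1 atm), 10% Pd/C, EtOAc, rt
Reagents that add atoms: none
Why: Hydrogenolysis of the benzyl ester over Pd/C at room temperature should free the ring B carboxylic acid while leaving the aryl ester link intact, which a hydrolytic deprotection would not spare.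

**Compound list**

1 | dibenzyl malonate | O=C(CC(=O)OCc1ccccc1)OCc1ccccc1 | starting material
2 | (E)-hex-4-en-3-one | CCC(=O)/C=C/C | starting material
3 | dibenzyl 2-(4-oxohexan-2-yl)malonate (racemic Michael adduct, not isolated) | CCC(=O)CC(C)C(C(=O)OCc1ccccc1)C(=O)OCc1ccccc1 | intermediate
4 | benzyl 3,6-dimethyl-2,4-dioxocyclohexane-1-carboxylate (mixture of diastereomers and enol tautomers) | O=C(OCc1ccccc1)C1C(C)CC(=O)C(C)C1=O | intermediate
5 | benzyl 3-chloro-3,6-dimethyl-2,4-dioxocyclohexane-1-carboxylate (mixture of diastereomers, not isolated) | O=C(OCc1ccccc1)C1C(C)CC(=O)C(C)(Cl)C1=O | intermediate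
6 | benzyl 2,4-dihydroxy-3,6-dimethylbenzoate | Cc1cc(O)c(C)c(O)c1C(=O)OCc1ccccc1 | intermediate
7 | benzyl 2,4-dimethoxy-3,6-dimethylbenzoate | COc1cc(C)c(C(=O)OCc2ccccc2)c(OC)c1C | intermediate
8 | 2,4-dimethoxy-3,6-dimethylbenzoic acid | COc1cc(C)c(C(=O)O)c(OC)c1C | intermediate
9 | 2,4-dimethoxy-3,6-dimethylbenzoic trifluoroacetic anhydride (not isolated) | COc1cc(C)c(C(=O)OC(=O)C(F)(F)F)c(OC)c1C | intermediate
10 | benzyl 4-[(2,4-dimethoxy-3,6-dimethylbenzoyl)oxy]-2-hydroxy-3,6-dimethylbenzoate | COc1cc(C)c(C(=O)Oc2cc(C)c(C(=O)OCc3ccccc3)c(O)c2C)c(OC)c1C | intermediate
11 | diffractaic acid | COc1cc(C)c(C(=O)Oc2cc(C)c(C(=O)O)c(O)c2C)c(OC)c1C | target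

**Step count**

Total: 6 steps. Longest linear sequence: 6 steps (1 and 2 → 4 → 6 → 7 → 8 → 10 → 11); the second portion of 6 enters at step 5.

**Steps most likely to fail**

Step 2. Chlorination may run on into the electron-rich C5 position of the freshly formed resorcinol ring, or the sequence may stall at the chlorodione because loss of HCl is slow. Fallback: setting out from 4, the ring would be dehydrogenated without any halogen by heating with Hg(OAc)2 (divalent mercury, 1.1 equiv) and NaOAc in AcOH at reflux. This mercuration–demercuration dehydrogenation of the enol deposits elemental mercury and cannot halogenate the arene. It returns to the route at 6 and makes no compound outside the list (F0).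

Step 5. Site selectivity of the acyl transfer may be lost, through acylation at the 2-oxygen or Friedel–Crafts attack at C5 of the phenol partner, and transfer from the doubly ortho-substituted acyl donor may be slow. Fallback: setting out from 8, the acid would be converted with (COCl)2 and catalytic DMF in CH2Cl2 into 2,4-dimethoxy-3,6-dimethylbenzoyl chloride F1. This would be added to 6 that has been stirred with K2CO3 in acetone (rt to reflux). Under base the more acidic, non-chelated 4-OH is the phenoxide formed and acylated, and no acid is present to promote C-acylation. The sequence returns to the route at 10.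

Step 1. Ring closure may be incomplete, the sequence stopping at the open-chain Michael adduct, with base-induced oligomerization of the enone and ester cleavage with decarboxylation during work-up as further losses. Fallback: setting out from 2, the annulation would be run in its long-established form with purchased dimethyl malonate (COC(=O)CC(=O)OC) and NaOMe in MeOH at reflux. It would pass through dimethyl 2-(4-oxohexan-2-yl)malonate F2 (not isolated) to methyl 3,6-dimethyl-2,4-dioxocyclohexane-1-carboxylate F3. Ester exchange of this β-keto ester with benzyl alcohol in refluxing toluene (catalytic DMAP, methanol distilled off; acylketene-type transesterification) would return to the route at 4.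

**Further compounds**

F0 | step 2 | none | none
F1 | step 5 | 2,4-dimethoxy-3,6-dimethylbenzoyl chloride | COc1cc(C)c(C(=O)Cl)c(OC)c1C
F2 | step 1 | dimethyl 2-(4-oxohexan-2-yl)malonate | CCC(=O)CC(C)C(C(=O)OC)C(=O)OC
F3 | step 1 | methyl 3,6-dimethyl-2,4-dioxocyclohexane-1-carboxylate | COC(=O)C1C(C)CC(=O)C(C)C1=O
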